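Numbering: C1 ester carbon, C2 its CH2, ring O1–O2–C3–C4–C5–C6 (O2 on C3, O1 on C6), side chain C7–C14 (stereocentre C10, alkene C11=C12).
Cuts: first C2–C3 (silyl ketene acetal plus cyclic peroxycarbenium ion). Then C5–C6 and O2–C3 together, which splits the 1,2-dioxane into a C6–O1–O2 triad and a C5–C4–C3 triad.
Enabling feature: C6 is a ketone carbon that already carries O1–O2, so it is a peroxycarbenium ion (C6 acceptor, O2 donor). C3 is at aldehyde level and 1,3 to C5, so C5–C4–C3 is a homoenolate, stored as the C3–C4–C5 ring of a 2-ethylcyclopropyl silyl ether (polarity reversal at C5).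
Forward: the C6–C14 ketone equivalent is built linearly and converted to its silyl peroxyketal. A formal [3+3] annulation with the cyclopropane closes the only ring, and C1–C2 is added last.
Stereochemistry: C10 comes from catalytic asymmetric ethylation and chirality transfer in a Claisen step. C4 comes from an auxiliary-controlled cyclopropanation. C6 is set in the [3+3] step (1,3-induction from C4, ring diastereomer removed). C3 is set by axial attack on a locked half-chair cation.

Key step: step 10

Assumption: the (S,S)-tartaramide boronate is taken to steer the zinc carbenoid to the face that gives the (1S,2S)-cyclopropane; if the sense is opposite, the equally available (R,R)-tartaramide is used.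
Remark: C6 of 9 and C3 of 18 are epimer mixtures of no consequence, because both centres pass through planar cations. Their SMILES carry no descriptor there.

Step 1
Reactants: 1 (E)-pent-2-enal
Product: 2 (3R,4E)-hept-4-en-3-ol
Conditions: Et2Zn (1.5 equiv), (2R)-(+)-3-exo-morpholinoisoborneol (5 mol %), hexane/toluene, 0 °C; aq NH4Cl
Reagents that add atoms: diethylzinc, CC[Zn]CC
Why: This is an amino-alcohol-catalysed enantioselective addition of a dialkylzinc to an enal, in which the chiral zinc aminoalkoxide delivers ethyl to one aldehyde face and so sets the carbinol centre as R.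

Step 2
Reactants: 2 (3R,4E)-hept-4-en-3-ol
Product: 4 ethyl (3R,4E)-3-ethylhept-4-enoate, via allyl ketene acetal 3 (not isolated)
Conditions: MeC(OEt)3 (6 equiv), EtCO2H (5 mol %), 140 °C, EtOH distilled off
Reagents that add atoms: triethyl orthoacetate, CC(OCC)(OCC)OCC
Why: The Johnson–Claisen rearrangement runs through a chair transition state with the carbinol ethyl group equatorial, which moves the C–O chirality suprafacially to the new C–C bond (future C10, R) and gives the E alkene (future C11=C12).

Step 3
Reactants: 4 ethyl (3R,4E)-3-ethylhept-4-enoate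
Product: 5 (3R,4E)-3-ethylhept-4-enal
Conditions: i-Bu2AlH (1.05 equiv), CH2Cl2, −78 °C; aq Rochelle salt
Reagents that add atoms: none
Why: Partial ester reduction with DIBAL-H stops at the low-temperature aluminium hemiacetal and touches neither the alkene nor the β-stereocentre.

Step 4
Reactants: 5 (3R,4E)-3-ethylhept-4-enal; 6 diethyl (2-oxobutyl)phosphonate
Product: 7 (4E,7R,8E)-7-ethylundeca-4,8-dien-3-one
Conditions: LiCl, i-Pr2NEt, MeCN, 23 °C
Reagents that add atoms: none
Why: Horner–Wadsworth–Emmons olefination under Masamune–Roush conditions should give the E enone with a base too weak to isomerise the skipped alkene, and it brings in C6, C7 and the C6 ethyl arm.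

Step 5
Reactants: 7 (4E,7R,8E)-7-ethylundeca-4,8-dien-3-one
Product: 8 (3Z,7R,8E)-7-ethyl-3-[(triethylsilyl)oxy]undeca-3,8-diene
Conditions: Et3SiH (1.2 equiv), RhCl(PPh3)3 (1 mol %), toluene, 50 °C
Reagents that add atoms: triethylsilane, CC[SiH](CC)CC
Why: Rhodium-catalysed 1,4-hydrosilylation of an enone with a monohydrosilane saturates only the conjugated C=C and gives one regiodefined silyl enol ether (its geometry is of no consequence), while the isolated 1,2-disubstituted alkene is inert.

Step 6
Reactants: 8 (3Z,7R,8E)-7-ethyl-3-[(triethylsilyl)oxy]undeca-3,8-diene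
Product: 9 (7R,8E)-7-ethyl-3-[(triethylsilyl)oxy]-3-[(triethylsilyl)peroxy]undec-8-ene
Conditions: O2 (1 atm), Et3SiH (2 equiv), Co(thd)2 [bis(2,2,6,6-tetramethylheptane-3,5-dionato)cobalt] (5 mol %), ClCH2CH2Cl, 23 °C
Reagents that add atoms: dioxygen, O=O; triethylsilane, CC[SiH](CC)CC
Why: Mukaiyama–Isayama cobalt-catalysed silylperoxidation is known for silyl enol ethers: H-atom transfer to the enol ether CH gives the α-silyloxy radical at C6, which traps O2 and is silylated, and the electron-rich enol ether should react ahead of the unactivated alkene.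

Step 7
Reactants: 10 (E)-but-1-en-1-ylboronic acid; 11 (2S,3S)-N,N,N′,N′-tetramethyltartaramide
Product: 12 (4S,5S)-2-[(E)-but-1-en-1-yl]-N,N,N′,N′-tetramethyl-1,3,2-dioxaborolane-4,5-dicarboxamide
Conditions: 4 Å molecular sieves, THF, 23 °C
Reagents that add atoms: none
Why: Condensation of a boronic acid with a 1,2-diol is driven by water removal and attaches the chiral auxiliary next to the alkene.

Step 8
Reactants: 12 (4S,5S)-2-[(E)-but-1-en-1-yl]-N,N,N′,N′-tetramethyl-1,3,2-dioxaborolane-4,5-dicarboxamide
Product: 14 (1S,2S)-2-ethylcyclopropan-1-ol, via cyclopropylboronate 13 (not isolated)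
Conditions: CH2I2, Zn–Cu couple, Et2O, reflux; then 30 % H2O2, KHCO3, THF, 0 °C
Reagents that add atoms: diiodomethane, ICI; hydrogen peroxide, OO
Why: Simmons–Smith cyclopropanation of an alkenylboronic tartaramide ester is a stereospecific syn addition (E alkene gives the trans ring) with the face chosen by the carbenoid-binding amide groups, which sets future C4 as S, and the C–B bond is then oxidised with retention under buffered conditions that spare the cyclopropanol.

Step 9
Reactants: 14 (1S,2S)-2-ethylcyclopropan-1-ol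
Product: 15 triethyl{[(1S,2S)-2-ethylcyclopropyl]oxy}silane
Conditions: Et3SiCl, imidazole, CH2Cl2, 0 °C
Reagents that add atoms: chlorotriethylsilane, CC[Si](Cl)(CC)CC
Why: Standard O-silylation under mild base turns the volatile and labile cyclopropanol into a storable homoenol silyl ether without ring opening.

Step 10
Reactants: 9 (7R,8E)-7-ethyl-3-[(triethylsilyl)oxy]-3-[(triethylsilyl)peroxy]undec-8-ene; 15 triethyl{[(1S,2S)-2-ethylcyclopropyl]oxy}silane (2.5 equiv)
Product: 18 (4S,6S)-4,6-diethyl-6-[(4R,5E)-4-ethyloct-5-en-1-yl]-3-[(triethylsilyl)oxy]-1,2-dioxane, via peroxycarbenium triflate 16 (not isolated), via silyl oxocarbenium triflate 17 (not isolated)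
Conditions: Et3SiOSO2CF3 (0.2 equiv), 2,6-di-tert-butyl-4-methylpyridine (0.3 equiv), CH2Cl2, −78 to −40 °C; Et3N quench; chromatography on Et3N-washed silica
Reagents that add atoms: none
Why: Proposed new method: Et3SiOTf removes the silyloxy group of 9 as (Et3Si)2O and leaves the O-silylperoxycarbenium ion 16, the C3–C5 σ-bond of the donor cyclopropane 15 attacks C6 through the unsubstituted C5 (homo-Mukaiyama SE2 opening, C5–C6 bond) and thereby unmasks C3 as the silyl oxocarbenium ion 17, and the silylperoxy oxygen O2 adds to C3 (O2–C3 bond) with release of Et3Si+ as the chain carrier. The closest known reaction types are the Lewis acid allylation, Mukaiyama and [3+2] alkene annulation reactions of silyl peroxyketals via peroxycarbenium ions and the intramolecular addition of cyclopropyl silyl ethers, as homoenol ethers, to oxocarbenium ions; what is new is their intermolecular merger into a formal [3+3] annulation. The 1,2-dioxane, the only ring formed, closes by 6-exo-trig attack of O2 on the C3=O+ bond. C4 comes in unchanged from 15 because none of its four bonds is touched, C3 arises as an anomeric mixture that step 11 erases, and C6 is fixed in the C5–C6 bond formation with C4 as the only control element (1,3-induction in a chair-like array with the C4 ethyl group equatorial), a bias that should be small because the ethyl and C7–C14 arms are alike up to their β-carbons, so the 4,6-trans ring diastereomer is taken off by chromatography at 18. The step needs cleavage of C3–C5 and not C3–C4, which the donor oxygen on C3 and the unhindered CH2 secure, and capture of 16 by 15 ahead of the remote C11=C12 alkene, which the excess of the more nucleophilic donor cyclopropane and the alkene's need to pass through a secondary cation secure. The O–O bond should survive because the promoter is a catalytic, non-reducing silyl Lewis acid at −78 °C and the hindered pyridine removes adventitious TfOH that would protonate 15.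

Step 11
Reactants: 18 (4S,6S)-4,6-diethyl-6-[(4R,5E)-4-ethyloct-5-en-1-yl]-3-[(triethylsilyl)oxy]-1,2-dioxane; 19 tert-butyl[(1-methoxyethenyl)oxy]dimethylsilane
Product: 21 methyl 2-{(3S,4S,6S)-4,6-diethyl-6-[(4R,5E)-4-ethyloct-5-en-1-yl]-1,2-dioxan-3-yl}acetate, via cyclic peroxycarbenium triflate 20 (not isolated)
Conditions: Et3SiOSO2CF3 (0.2 equiv), CH2Cl2, −78 °C; aq NaHCO3
Reagents that add atoms: none
Why: This is a Lewis acid substitution of a cyclic peroxyacetal by a silyl ketene acetal (Mukaiyama type, known for 3-alkoxy cyclic peroxides) through cation 20, whose half-chair is locked with the C4 ethyl group pseudoequatorial because the other half-chair would put the C4 and C6 ethyl groups syn-diaxial, so the stereoelectronically preferred axial attack should lead straight to the chair with CH2CO2Me axial, that is 3,4-cis (3S).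

Compound list
1 | (E)-pent-2-enal | CC/C=C/C=O | starting material
2 | (3R,4E)-hept-4-en-3-ol | CC/C=C/[C@H](O)CC | intermediate
3 | (3R,4E)-3-[(1-ethoxyethenyl)oxy]hept-4-ene | C=C(OCC)O[C@H](CC)/C=C/CC | intermediate
4 | ethyl (3R,4E)-3-ethylhept-4-enoate | CC/C=C/[C@H](CC)CC(=O)OCC | intermediate
5 | (3R,4E)-3-ethylhept-4-enal | CC/C=C/[C@H](CC)CC=O | intermediate
6 | diethyl (2-oxobutyl)phosphonate | CCC(=O)CP(=O)(OCC)OCC | starting material
7 | (4E,7R,8E)-7-ethylundeca-4,8-dien-3-one | CC/C=C/[C@H](CC)C/C=C/C(=O)CC | intermediate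
8 | (3Z,7R,8E)-7-ethyl-3-[(triethylsilyl)oxy]undeca-3,8-diene | CC/C=C/[C@H](CC)CC/C=C(\O[Si](CC)(CC)CC)CC | intermediate
9 | (7R,8E)-7-ethyl-3-[(triethylsilyl)oxy]-3-[(triethylsilyl)peroxy]undec-8-ene (both C3 epimers) | CC/C=C/[C@H](CC)CCCC(CC)(O[Si](CC)(CC)CC)OO[Si](CC)(CC)CC | intermediate
10 | (E)-but-1-en-1-ylboronic acid | CC/C=C/B(O)O | starting material
11 | (2S,3S)-N,N,N′,N′-tetramethyltartaramide | CN(C)C(=O)[C@@H](O)[C@H](O)C(=O)N(C)C | starting material
12 | (4S,5S)-2-[(E)-but-1-en-1-yl]-N,N,N′,N′-tetramethyl-1,3,2-dioxaborolane-4,5-dicarboxamide | CN(C)C(=O)[C@H]1OB(/C=C/CC)O[C@@H]1C(=O)N(C)C | intermediate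
13 | (4S,5S)-2-[(1S,2S)-2-ethylcyclopropyl]-N,N,N′,N′-tetramethyl-1,3,2-dioxaborolane-4,5-dicarboxamide | CN(C)C(=O)[C@H]1OB([C@H]2C[C@@H]2CC)O[C@@H]1C(=O)N(C)C | intermediate
14 | (1S,2S)-2-ethylcyclopropan-1-ol | C1[C@H](CC)[C@H]1O | intermediate
15 | triethyl{[(1S,2S)-2-ethylcyclopropyl]oxy}silane | C1[C@H](CC)[C@H]1O[Si](CC)(CC)CC | intermediate
16 | [(7R,8E)-7-ethylundec-8-en-3-ylidene][(triethylsilyl)oxy]oxonium triflate | CC/C=C/[C@H](CC)CCCC(CC)=[O+]O[Si](CC)(CC)CC.[O-]S(=O)(=O)C(F)(F)F | intermediate
17 | {(2S,4S,8R,9E)-2,4,8-triethyl-4-[(triethylsilyl)peroxy]dodec-9-en-1-ylidene}(triethylsilyl)oxonium triflate | CC/C=C/[C@H](CC)CCC[C@](CC)(OO[Si](CC)(CC)CC)C[C@H](CC)C=[O+][Si](CC)(CC)CC.[O-]S(=O)(=O)C(F)(F)F | intermediate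
18 | (4S,6S)-4,6-diethyl-6-[(4R,5E)-4-ethyloct-5-en-1-yl]-3-[(triethylsilyl)oxy]-1,2-dioxane (both C3 anomers) | CC/C=C/[C@H](CC)CCC[C@@]1(CC)C[C@H](CC)C(O[Si](CC)(CC)CC)OO1 | intermediate
19 | tert-butyl[(1-methoxyethenyl)oxy]dimethylsilane | C=C(OC)O[Si](C)(C)C(C)(C)C | starting material
20 | (4S,6S)-4,6-diethyl-6-[(4R,5E)-4-ethyloct-5-en-1-yl]-5,6-dihydro-4H-1,2-dioxin-2-ium triflate | CC/C=C/[C@H](CC)CCC[C@@]1(CC)C[C@H](CC)C=[O+]O1.[O-]S(=O)(=O)C(F)(F)F | intermediate
21 | methyl 2-{(3S,4S,6S)-4,6-diethyl-6-[(4R,5E)-4-ethyloct-5-en-1-yl]-1,2-dioxan-3-yl}acetate | CC/C=C/[C@H](CC)CCC[C@@]1(CC)C[C@H](CC)[C@H](CC(=O)OC)OO1 | target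

Total step count: 11. Longest linear sequence: 8 steps (steps 1–6, 10, 11).

Steps most likely to fail

1. Step 10 (new method).
- Risk: the σ-bond of 15 may capture cation 16 too slowly, so that attack by the C11=C12 alkene, proton loss or O–O heterolysis takes over. The two faces of C6 may also be told apart poorly.
- Fallback: known chemistry with classical polarity, making the two bonds one after the other. It sets out from 8 and 15 and comes back at 21.
- Dilute HCl in THF hydrolyses 8 to (7R,8E)-7-ethylundec-8-en-3-one F1.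
- NBS in CH2Cl2 opens 15 at its CH2 carbon to (2R)-2-(bromomethyl)butanal F2. HC(OMe)3 and catalytic TsOH convert this into (2R)-1-bromo-2-(dimethoxymethyl)butane F3.
- Bromine–lithium exchange with t-BuLi at −78 °C gives [(2R)-2-(dimethoxymethyl)butyl]lithium F4, a classical homoenolate equivalent. It adds to F1 in the presence of CeCl3 to give (2S,8R,9E)-2,4,8-triethyl-1,1-dimethoxydodec-9-en-4-ol F5 (C5–C6 bond, both epimers at the carbinol carbon).
- Acid-catalysed perhydrolysis (50 % H2O2, catalytic H2SO4) exchanges the tertiary OH for OOH to give (2S,8R,9E)-2,4,8-triethyl-1,1-dimethoxydodec-9-en-4-yl hydroperoxide F6.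
- F6 closes onto the acetal under the same acid to (4S,6S)-4,6-diethyl-6-[(4R,5E)-4-ethyloct-5-en-1-yl]-3-methoxy-1,2-dioxane F7 (O2–C3 bond), obtained after chromatographic removal of the C6 epimer.
- F7 and 19 under the conditions of step 11 should give 21.

2. Step 11.
- Risk: attack on the equatorial face next to the C4 ethyl group (poor facial selectivity at C3), or proton loss from C4 of cation 20.

3. Step 6.
- Risk: H-atom transfer to the C11=C12 alkene as well (loss of chemoselectivity), or hydrolysis of the enol ether.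
- Fallback: a polar instead of a radical route, setting out from 8 and coming back at 9.
- Anhydrous H2O2 in Et2O with catalytic pyridinium p-toluenesulfonate at 0 °C adds across the enol ether in the Markovnikov sense. This is the acid-catalysed perketalisation of enol ethers, and it gives (7R,8E)-7-ethyl-3-[(triethylsilyl)oxy]undec-8-en-3-yl hydroperoxide F8.
- Et3SiCl and imidazole then silylate the hydroperoxide to 9.

Further compounds
F1 | step 10 | (7R,8E)-7-ethylundec-8-en-3-one | CC/C=C/[C@H](CC)CCCC(=O)CC
F2 | step 10 | (2R)-2-(bromomethyl)butanal | BrC[C@H](CC)C=O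
F3 | step 10 | (2R)-1-bromo-2-(dimethoxymethyl)butane | BrC[C@H](CC)C(OC)OC
F4 | step 10 | [(2R)-2-(dimethoxymethyl)butyl]lithium | [Li]C[C@H](CC)C(OC)OC
F5 | step 10 | (2S,8R,9E)-2,4,8-triethyl-1,1-dimethoxydodec-9-en-4-ol (both C4 epimers) | CC/C=C/[C@H](CC)CCCC(O)(CC)C[C@H](CC)C(OC)OC
F6 | step 10 | (2S,8R,9E)-2,4,8-triethyl-1,1-dimethoxydodec-9-en-4-yl hydroperoxide (both C4 epimers) | CC/C=C/[C@H](CC)CCCC(OO)(CC)C[C@H](CC)C(OC)OC
F7 | step 10 | (4S,6S)-4,6-diethyl-6-[(4R,5E)-4-ethyloct-5-en-1-yl]-3-methoxy-1,2-dioxane (both C3 anomers) | CC/C=C/[C@H](CC)CCC[C@@]1(CC)C[C@H](CC)C(OC)OO1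
F8 | step 6 | (7R,8E)-7-ethyl-3-[(triethylsilyl)oxy]undec-8-en-3-yl hydroperoxide (both C3 epimers) | CC/C=C/[C@H](CC)CCCC(CC)(OO)O[Si](CC)(CC)CC
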